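**Retrosynthetic overview** (atisane numbering: C3 lactone carbonyl, C9 lactone-bearing carbon, C10 methyl-bearing carbon, C14 acetoxy carbon, C15 ketone, C16=C17 methylene)
1. Late stage: the C15 ketone comes from allylic oxidation, the C14 acetate from a ketone, and the bicyclo[2.2.2]octane from closure of a propargyl-derived vinyl radical (C16) onto a C12=C13 enone in tricycle 19.
2. Key disconnection: lactone ring A hides a 5,6-dihydropyran-2-one retron. The acylated, fully substituted carbinol C9 sits next to quaternary C10, and C1–C2 lead to carbonyl C3, so ring A = ketone C9=O + vinylketene C10=C1–C2=C3=O, and the vinylketene = allyl unit + CO. Because C10 is tied to C8 (alpha to C9) through C5–C6–C7, the C9–C10 bond also closes ring B. One carbonylative annulation of allylic phosphate 14 onto a prochiral 2,2-disubstituted cyclohexane-1,3-dione therefore makes C2–C3, C9–C10 and C3–O, rings A and B, and the C8/C9/C10 triad from the single stereocentre C5.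
3. Precursor 14: (Z)-3-iodobutenol (C20, C10, C1, C2) + acrylate (C5–C7, Heck) + isopropenylboron (asymmetric 1,4-addition, sets C5) + cyclohexane-1,3-dione (ring C, reductive alkylation) + silylpropargyl bromide (C15–C17).
4. Ring order: ring C (purchased) → rings B and A together (step 10) → bicyclo[2.2.2]octane (step 13) → oxidation-state adjustments.

Key step: step 10

Step 1
Reactants: 1 but-2-yn-1-ol
Product: 2 (2Z)-3-iodobut-2-en-1-ol
Conditions: NaAlH2(OCH2CH2OMe)2, THF, 0 °C to rt; then I2, −78 to 0 °C
Reagents that add atoms: iodine, II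
Why: Alkoxide-directed trans-hydroalumination of the propargylic alcohol and iodinolysis of the vinyl–aluminium bond with retention should give the Z-configured 3-iodo allylic alcohol (hydroalumination–iodination).

Step 2
Reactants: 2 (2Z)-3-iodobut-2-en-1-ol
Product: 3 tert-butyl{[(2Z)-3-iodobut-2-en-1-yl]oxy}dimethylsilane
Conditions: TBSCl, imidazole, DMF, rt
Reagents that add atoms: tert-butyldimethylsilyl chloride, CC(C)(C)[Si](C)(C)Cl
Why: Silyl ether protection of the primary alcohol, which would otherwise add in an oxa-Michael sense to the dienoate made next.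

Step 3
Reactants: 3 tert-butyl{[(2Z)-3-iodobut-2-en-1-yl]oxy}dimethylsilane; 4 methyl acrylate
Product: 5 methyl (2E,4Z)-6-[(tert-butyldimethylsilyl)oxy]-4-methylhexa-2,4-dienoate
Conditions: Pd(OAc)2 (5 mol%), K2CO3, Bu4NCl, DMF, rt
Reagents that add atoms: none
Why: Heck reaction under ligand-free phase-transfer conditions, in which syn-carbopalladation and syn-β-hydride elimination give the 2E olefin while the alkenyl iodide geometry (4Z) is retained.

Step 4
Reactants: 5 methyl (2E,4Z)-6-[(tert-butyldimethylsilyl)oxy]-4-methylhexa-2,4-dienoate; 6 isopropenylboronic acid pinacol ester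
Product: 7 methyl (3S,4Z)-6-[(tert-butyldimethylsilyl)oxy]-4-methyl-3-(prop-1-en-2-yl)hex-4-enoate
Conditions: [Rh(cod)OH]2 (2.5 mol%), (R)-BINAP (6 mol%), dioxane/H2O (10:1), 60 °C
Reagents that add atoms: none
Why: Rhodium-catalysed asymmetric conjugate addition of an alkenylboron reagent (Hayashi–Miyaura reaction), where 1,4-addition is expected because the γ,δ-olefin is trisubstituted and γ-branched, and the (R)-BINAP complex is predicted by the usual quadrant model to deliver isopropenyl to the Re face of C3, setting the (S) centre (C5 of the target).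

Step 5
Reactants: 7 methyl (3S,4Z)-6-[(tert-butyldimethylsilyl)oxy]-4-methyl-3-(prop-1-en-2-yl)hex-4-enoate
Product: 8 (3S,4Z)-6-[(tert-butyldimethylsilyl)oxy]-4-methyl-3-(prop-1-en-2-yl)hex-4-enal
Conditions: i-Bu2AlH (1.05 equiv), CH2Cl2, −78 °C; aq. potassium sodium tartrate
Reagents that add atoms: none
Why: Partial ester reduction stops at the aluminium hemiacetal at −78 °C and releases the aldehyde on work-up, and the β-stereocentre cannot enolise.

Step 6
Reactants: 8 (3S,4Z)-6-[(tert-butyldimethylsilyl)oxy]-4-methyl-3-(prop-1-en-2-yl)hex-4-enal; 9 cyclohexane-1,3-dione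
Product: 10 2-[(3S,4Z)-6-[(tert-butyldimethylsilyl)oxy]-4-methyl-3-(prop-1-en-2-yl)hex-4-en-1-yl]cyclohexane-1,3-dione
Conditions: Hantzsch ester (1.05 equiv), L-proline (20 mol%), CH2Cl2, rt
Reagents that add atoms: none
Why: Organocatalytic reductive alkylation, in which Knoevenagel condensation gives the alkylidene dione and the Hantzsch ester reduces it by conjugate hydride transfer, so C-monoalkylation is obtained without O-alkylation.

Step 7
Reactants: 10 2-[(3S,4Z)-6-[(tert-butyldimethylsilyl)oxy]-4-methyl-3-(prop-1-en-2-yl)hex-4-en-1-yl]cyclohexane-1,3-dione; 11 3-bromo-1-(trimethylsilyl)prop-1-yne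
Product: 12 2-[(3S,4Z)-6-[(tert-butyldimethylsilyl)oxy]-4-methyl-3-(prop-1-en-2-yl)hex-4-en-1-yl]-2-[3-(trimethylsilyl)prop-2-yn-1-yl]cyclohexane-1,3-dione
Conditions: K2CO3, acetone, 56 °C
Reagents that add atoms: none
Why: C-alkylation of the 2-alkyl-1,3-dione enolate with the reactive propargylic bromide should give the 2,2-disubstituted dione, whose quaternary carbon (C8) is still prochiral.

Step 8
Reactants: 12 2-[(3S,4Z)-6-[(tert-butyldimethylsilyl)oxy]-4-methyl-3-(prop-1-en-2-yl)hex-4-en-1-yl]-2-[3-(trimethylsilyl)prop-2-yn-1-yl]cyclohexane-1,3-dione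
Product: 13 2-[(3S,4Z)-6-hydroxy-4-methyl-3-(prop-1-en-2-yl)hex-4-en-1-yl]-2-[3-(trimethylsilyl)prop-2-yn-1-yl]cyclohexane-1,3-dione
Conditions: CSA (10 mol%), MeOH/CH2Cl2, 0 °C
Reagents that add atoms: none
Why: Acid-catalysed methanolysis (desilylation) removes the primary silyl ether while the alkynylsilane and the non-enolisable dione are untouched.

Step 9
Reactants: 13 2-[(3S,4Z)-6-hydroxy-4-methyl-3-(prop-1-en-2-yl)hex-4-en-1-yl]-2-[3-(trimethylsilyl)prop-2-yn-1-yl]cyclohexane-1,3-dione
Product: 14 (2Z,4S)-6-{2,6-dioxo-1-[3-(trimethylsilyl)prop-2-yn-1-yl]cyclohexyl}-3-methyl-4-(prop-1-en-2-yl)hex-2-en-1-yl diethyl phosphate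
Conditions: (EtO)2P(O)Cl, pyridine, DMAP (cat.), CH2Cl2, 0 °C
Reagents that add atoms: diethyl chlorophosphate, CCOP(=O)(Cl)OCC
Why: Phosphorylation of the primary allylic alcohol gives the ionisable allylic phosphate without touching the Z olefin.

Step 10
Reactants: 14 (2Z,4S)-6-{2,6-dioxo-1-[3-(trimethylsilyl)prop-2-yn-1-yl]cyclohexyl}-3-methyl-4-(prop-1-en-2-yl)hex-2-en-1-yl diethyl phosphate
Product: 16 tricyclic unsaturated keto-lactone (rings A/B/C), via vinylketene 15 (not isolated)
Conditions: Pd2(dba)3 (2.5 mol%), PPh3 (10 mol%), CO (30 atm), i-Pr2NEt (2 equiv), DMAP (20 mol%), THF (0.01 M), 60 °C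
Reagents that add atoms: carbon monoxide, [C-]#[O+]
Why: Proposed new method: zerovalent palladium ionises the allylic phosphate, CO inserts at the unhindered CH2 terminus of the π-allyl complex (new C2–C3 bond) and the amine converts the β,γ-unsaturated acyl-palladium into the (Z)-vinylketene 15 (or its acyl-ammonium dienolate), whose γ-carbon C10 adds to one ketone of the dione while the carbonyl oxygen is acylated at C3; this formal [4+2] is the intramolecular, ketone-trapped combination of two known reaction types, the palladium-catalysed carbonylation of allylic phosphates or halides to vinylketenes (otherwise captured by imines in Staudinger cycloadditions) and the Lewis-base-catalysed vinylketene–carbonyl [4+2] lactonisation. Ring B closes by 6-exo-trig attack of C10 on C9=O (new C9–C10 bond between two fully substituted carbons), and ring A closes in the same hetero-Diels–Alder sense or stepwise by 6-exo-trig lactonisation of the aldolate onto the acyl-ammonium or acyl-palladium carbon. C10 and C9 are controlled by the C5 stereocentre and the Z olefin: with the tether on the inner position of the s-cis diene only the cis-fused lactone can form, and a chair-like ring B with the isopropenyl group equatorial puts the new methyl axial, cis to isopropenyl, and the new C–O bond axial. C8 is set by the choice between the two ketones, expected to follow from attack on the cyclohexanedione carbonyl anti to the adjacent propargyl arm, which leaves that arm equatorial on ring B and the small trigonal spectator carbonyl in the axial site. The step needs γ- over α-attack (α-attack would close an eight-membered ring), retention of the Z geometry (the π-allyl can isomerise only through a tertiary σ-allyl, slower than CO insertion under pressure) and carbonyl capture ahead of ketene dimerisation or [2+2] addition to the isopropenyl group, for which high dilution, moderate temperature and a nucleophilic amine co-catalyst are chosen.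

Step 11
Reactants: 16 tricyclic unsaturated keto-lactone
Product: 18 tricyclic saturated keto-lactone with free propargyl group, via silylalkyne lactone 17 (not isolated)
Conditions: [(Ph3P)CuH]6 (0.4 equiv), PhMe, H2O (2 equiv), rt; then K2CO3 (cat.), MeOH, 0 °C
Reagents that add atoms: none
Why: Copper hydride conjugate reduction is selective for the α,β-unsaturated lactone over the isolated ketone, the isopropenyl group and the silylalkyne, and carbonate-catalysed methanolysis then cleaves the alkynyl–silicon bond (protodesilylation).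

Step 12
Reactants: 18 tricyclic saturated keto-lactone with free propargyl group
Product: 19 tricyclic C12=C13 enone lactone
Conditions: IBX (2.5 equiv), DMSO/PhF (1:2), 70 °C
Reagents that add atoms: none
Why: IBX-mediated ketone dehydrogenation can only occur toward C13, the other α-carbon (C8) being quaternary, and should give the C12=C13 enone.

Step 13
Reactants: 19 tricyclic C12=C13 enone lactone
Product: 21 tetracyclic keto-lactone with bicyclo[2.2.2]octane and exocyclic methylene, via vinylstannane 20 (not isolated)
Conditions: Bu3SnH (1.5 equiv), AIBN (cat.), PhH (0.01 M), 80 °C, slow addition; then wet silica gel, CH2Cl2, rt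
Reagents that add atoms: none
Why: Stannyl-radical addition to the alkyne terminus gives the C16 vinyl radical, which closes onto the enone β-carbon C12 (polarity-matched, six-membered ring, α-keto radical) to form the bicyclo[2.2.2]octane with the bridgehead C12 fixed by the cage, and protodestannylation leaves the exocyclic methylene (vinyl radical cyclisation).

Step 14
Reactants: 21 tetracyclic keto-lactone with bicyclo[2.2.2]octane and exocyclic methylene
Product: 22 C14 alcohol
Conditions: SmI2 (2.5 equiv), THF/H2O, 0 °C, short reaction time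
Reagents that add atoms: none
Why: Single-electron (ketyl) reduction under thermodynamic control should place the C14 hydroxyl on the open face syn to the C15–C16 bridge and the hydrogen against the axial C20 methyl, the opposite of hydride delivery from the open face, while the lactone reacts much more slowly.

Step 15
Reactants: 22 C14 alcohol
Product: 23 C14 acetate
Conditions: Ac2O, DMAP, pyridine, rt
Reagents that add atoms: acetic anhydride, CC(=O)OC(C)=O
Why: DMAP-catalysed acetylation of the secondary alcohol on the open face of the cage.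

Step 16
Reactants: 23 C14 acetate
Product: 25 crotobarin, via allylic alcohol 24 (not isolated)
Conditions: SeO2 (0.5 equiv), t-BuOOH, CH2Cl2, rt; then Dess–Martin periodinane, NaHCO3, CH2Cl2, rt
Reagents that add atoms: selenium dioxide, O=[Se]=O; tert-butyl hydroperoxide, CC(C)(C)OO
Why: Riley allylic oxidation (ene reaction then [2,3]-shift) should hydroxylate C15, the only allylic position of the exocyclic olefin that needs no bridgehead double bond and a CH2 favoured over the isopropenyl methyl, and Dess–Martin oxidation then gives the α-methylene ketone.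

**Compound list**
1 | but-2-yn-1-ol | CC#CCO | starting material
2 | (2Z)-3-iodobut-2-en-1-ol | I/C(C)=C\CO | intermediate
3 | tert-butyl{[(2Z)-3-iodobut-2-en-1-yl]oxy}dimethylsilane | I/C(C)=C\CO[Si](C)(C)C(C)(C)C | intermediate
4 | methyl acrylate | C=CC(=O)OC | starting material
5 | methyl (2E,4Z)-6-[(tert-butyldimethylsilyl)oxy]-4-methylhexa-2,4-dienoate | COC(=O)/C=C/C(C)=C\CO[Si](C)(C)C(C)(C)C | intermediate
6 | isopropenylboronic acid pinacol ester | CC(=C)B1OC(C)(C)C(C)(C)O1 | starting material
7 | methyl (3S,4Z)-6-[(tert-butyldimethylsilyl)oxy]-4-methyl-3-(prop-1-en-2-yl)hex-4-enoate | COC(=O)C[C@@H](C(=C)C)/C(C)=C\CO[Si](C)(C)C(C)(C)C | intermediate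
8 | (3S,4Z)-6-[(tert-butyldimethylsilyl)oxy]-4-methyl-3-(prop-1-en-2-yl)hex-4-enal | O=CC[C@@H](C(=C)C)/C(C)=C\CO[Si](C)(C)C(C)(C)C | intermediate
9 | cyclohexane-1,3-dione | O=C1CCCC(=O)C1 | starting material
10 | 2-[(3S,4Z)-6-[(tert-butyldimethylsilyl)oxy]-4-methyl-3-(prop-1-en-2-yl)hex-4-en-1-yl]cyclohexane-1,3-dione (drawn as diketone; enolised in solution) | O=C1CCCC(=O)C1CC[C@@H](C(=C)C)/C(C)=C\CO[Si](C)(C)C(C)(C)C | intermediate
11 | 3-bromo-1-(trimethylsilyl)prop-1-yne | C[Si](C)(C)C#CCBr | starting material
12 | 2-[(3S,4Z)-6-[(tert-butyldimethylsilyl)oxy]-4-methyl-3-(prop-1-en-2-yl)hex-4-en-1-yl]-2-[3-(trimethylsilyl)prop-2-yn-1-yl]cyclohexane-1,3-dione | C[Si](C)(C)C#CCC1(CC[C@@H](C(=C)C)/C(C)=C\CO[Si](C)(C)C(C)(C)C)C(=O)CCCC1=O | intermediate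
13 | 2-[(3S,4Z)-6-hydroxy-4-methyl-3-(prop-1-en-2-yl)hex-4-en-1-yl]-2-[3-(trimethylsilyl)prop-2-yn-1-yl]cyclohexane-1,3-dione | C[Si](C)(C)C#CCC1(CC[C@@H](C(=C)C)/C(C)=C\CO)C(=O)CCCC1=O | intermediate
14 | (2Z,4S)-6-{2,6-dioxo-1-[3-(trimethylsilyl)prop-2-yn-1-yl]cyclohexyl}-3-methyl-4-(prop-1-en-2-yl)hex-2-en-1-yl diethyl phosphate | C[Si](C)(C)C#CCC1(CC[C@@H](C(=C)C)/C(C)=C\COP(=O)(OCC)OCC)C(=O)CCCC1=O | intermediate
15 | vinylketene: (3Z,5S)-7-{2,6-dioxo-1-[3-(trimethylsilyl)prop-2-yn-1-yl]cyclohexyl}-4-methyl-5-(prop-1-en-2-yl)hepta-1,3-dien-1-one | C[Si](C)(C)C#CCC1(CC[C@@H](C(=C)C)/C(C)=C\C=C=O)C(=O)CCCC1=O | intermediate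
16 | tricyclic unsaturated keto-lactone: 5,6-dihydropyran-2-one (ring A, C1=C2) cis-fused at C9–C10 to carbocycle B, which is fused at C8–C9 to cyclohexanone C (C14=O); C8 carries CH2C≡CSiMe3; O9, C1 and the propargyl arm on one face of ring B, C20 methyl, isopropenyl and C14 on the other | C[Si](C)(C)C#CC[C@]23CC[C@@H](C(=C)C)[C@]4(C)C=CC(=O)O[C@@]42CCCC3=O | intermediate
17 | silylalkyne lactone: 1,2-dihydro derivative of 16 | C[Si](C)(C)C#CC[C@]23CC[C@@H](C(=C)C)[C@]4(C)CCC(=O)O[C@@]42CCCC3=O | intermediate
18 | tricyclic saturated keto-lactone with free propargyl group on C8 | C#CC[C@]23CC[C@@H](C(=C)C)[C@]4(C)CCC(=O)O[C@@]42CCCC3=O | intermediate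
19 | tricyclic enone lactone (C14=O, C12=C13) with propargyl group on C8 | C#CC[C@]23CC[C@@H](C(=C)C)[C@]4(C)CCC(=O)O[C@@]42CC=CC3=O | intermediate
20 | vinylstannane: bicyclo[2.2.2]octanone with C16=C17H–SnBu3 (olefin geometry not defined) | CCCC[Sn](CCCC)(CCCC)C=C1C[C@]23CC[C@@H](C(=C)C)[C@]4(C)CCC(=O)O[C@@]42C[C@H]1CC3=O | intermediate
21 | tetracyclic keto-lactone: 14-oxo, 16(17)-methylene, bicyclo[2.2.2]octane closed | C=C1C[C@]23CC[C@@H](C(=C)C)[C@]4(C)CCC(=O)O[C@@]42C[C@H]1CC3=O | intermediate
22 | C14 alcohol (hydroxyl syn to the C15–C16 bridge) | C=C1C[C@]23CC[C@@H](C(=C)C)[C@]4(C)CCC(=O)O[C@@]42C[C@H]1C[C@@H]3O | intermediate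
23 | C14 acetate (15-deoxocrotobarin) | C=C1C[C@]23CC[C@@H](C(=C)C)[C@]4(C)CCC(=O)O[C@@]42C[C@H]1C[C@@H]3OC(C)=O | intermediate
24 | allylic alcohol: 15-hydroxy derivative of 23 (C15 epimers) | C=C1C(O)[C@]23CC[C@@H](C(=C)C)[C@]4(C)CCC(=O)O[C@@]42C[C@H]1C[C@@H]3OC(C)=O | intermediate
25 | crotobarin (5S,8S,9S,10S,12R,14S in atisane numbering) | C=C1C(=O)[C@]23CC[C@@H](C(=C)C)[C@]4(C)CCC(=O)O[C@@]42C[C@H]1C[C@@H]3OC(C)=O | target

**Total step count:** 16. **Longest linear sequence:** 16 steps (from but-2-yn-1-ol 1).

**Steps most likely to fail**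

Step 10 (proposed new method). The acyl-palladium or vinylketene may be consumed before the hindered ketone traps it, by [2+2] addition to the isopropenyl group, by 1,5-hydrogen shift, or after loss of the Z geometry in the π-allyl stage. The choice between the two ketones may also be poorly selective. Fallback, from 14: palladium-catalysed borylation (B2pin2, Pd2(dba)3, DMSO, 50 °C) should give the (Z)-allyl pinacolboronate F1. Heating in toluene brings about intramolecular allylboration of one dione carbonyl through a closed chair transition state (same stereochemical logic as step 10) and, after aqueous work-up, gives the tertiary homoallylic alcohol F2 with a vinyl group on C10. Linear-selective hydroformylation of that vinyl group (Rh(acac)(CO)2, Xantphos, CO/H2, toluene, 80 °C) gives an aldehyde that closes onto the C9 hydroxyl as the lactol F3. Oxidation (TEMPO, PhI(OAc)2) gives 17, where the route is rejoined; 17 is desilylated to 18 as in the second stage of step 11.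

Step 4. Carbometalation may occur at the γ,δ-olefin (1,6-addition), the α-branched alkenylboron reagent may protodeboronate, or facial discrimination on the hindered dienoate may be poor. Fallback, from 5: saponification (LiOH, THF/H2O) gives the dienoic acid F4. Mixed-anhydride coupling (t-BuCOCl, Et3N, then lithiated (R)-4-phenyloxazolidin-2-one) gives the N-dienoyl imide F5. Copper-promoted addition of CH2=C(CH3)MgBr (CuBr·SMe2, THF, −78 °C) to the chelated s-cis imide, anti to the phenyl group, should give the (3S) adduct F6. Methanolysis (NaOMe, MeOH, 0 °C) returns ester 7.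

Step 14. Hydrogen delivery to C14 from the open face would leave the hydroxyl pressed against the C20 methyl (the C14 epimer), and prolonged exposure could start to reduce the lactone. Fallback, from 21: NaBH4 (MeOH, 0 °C) delivers hydride from the open face and should give the C14-epimeric alcohol F7. A Mitsunobu reaction with acetic acid (PPh3, DIAD, THF), in which acetate enters from the open face with inversion, installs the acetate directly and returns to the route at 23.

**Further compounds**
F1 | step 10 | 2-[(3S,4Z)-4-methyl-3-(prop-1-en-2-yl)-6-(4,4,5,5-tetramethyl-1,3,2-dioxaborolan-2-yl)hex-4-en-1-yl]-2-[3-(trimethylsilyl)prop-2-yn-1-yl]cyclohexane-1,3-dione | C[Si](C)(C)C#CCC1(CC[C@@H](C(=C)C)/C(C)=C\CB2OC(C)(C)C(C)(C)O2)C(=O)CCCC1=O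
F2 | step 10 | bicyclic tertiary homoallylic alcohol (C9–OH, C10 vinyl and methyl, C14 ketone, C8 silylpropargyl) | C[Si](C)(C)C#CC[C@]23CC[C@@H](C(=C)C)[C@](C)(C=C)[C@@]2(O)CCCC3=O
F3 | step 10 | lactol corresponding to 17 (C3 hemiacetal, anomers) | C[Si](C)(C)C#CC[C@]23CC[C@@H](C(=C)C)[C@]4(C)CCC(O)O[C@@]42CCCC3=O
F4 | step 4 | (2E,4Z)-6-[(tert-butyldimethylsilyl)oxy]-4-methylhexa-2,4-dienoic acid | OC(=O)/C=C/C(C)=C\CO[Si](C)(C)C(C)(C)C
F5 | step 4 | (4R)-3-[(2E,4Z)-6-[(tert-butyldimethylsilyl)oxy]-4-methylhexa-2,4-dienoyl]-4-phenyl-1,3-oxazolidin-2-one | O=C(/C=C/C(C)=C\CO[Si](C)(C)C(C)(C)C)N1[C@H](c2ccccc2)COC1=O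
F6 | step 4 | (4R)-3-[(3S,4Z)-6-[(tert-butyldimethylsilyl)oxy]-4-methyl-3-(prop-1-en-2-yl)hex-4-enoyl]-4-phenyl-1,3-oxazolidin-2-one | O=C(C[C@@H](C(=C)C)/C(C)=C\CO[Si](C)(C)C(C)(C)C)N1[C@H](c2ccccc2)COC1=O
F7 | step 14 | C14 epimer of alcohol 22 | C=C1C[C@]23CC[C@@H](C(=C)C)[C@]4(C)CCC(=O)O[C@@]42C[C@H]1C[C@H]3O
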